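**Strategy.** Ring A is built, not benzylated. Its C2–C3–C4 triad, C(4-hydroxybenzyl)–C(OH)–C(4-hydroxybenzyl), is a disguised 1,5-diarylpentan-3-one (acetone plus two 4-oxybenzaldehydes). The other triad, C1(O)–C6–C5(CH2CH2Ar), is a 5-arylpent-2-ynoate. A [3+3] Michael–Dieckmann benzannulation of these fragments forms the C4–C5 and C1–C2 ring bonds. In one operation it delivers the resorcinol ring with two benzyl groups, both oxygens and the bibenzyl tether, which is never made by joining two arenes. One ring position stays open; O-methylation, a Friedel–Crafts benzylation there, a ring-B benzyl cross-coupling and global hydrogenolysis finish the route.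

Key step: step 5

Remark: the target has no stereocentre and no stereogenic double bond; it is achiral, so no step has to set or preserve configuration. Ring A is numbered as in the target SMILES (C1 OMe, C3 OH, C5 CH2CH2Ar).

Step 1
Reactants: 1 4-(benzyloxy)benzaldehyde (2 equiv); 2 acetone
Product: 3 (1E,4E)-1,5-bis[4-(benzyloxy)phenyl]penta-1,4-dien-3-one
Conditions: NaOH (cat.), EtOH–H2O, rt
Reagents that add atoms: none
Why: Double Claisen–Schmidt condensation, in which acetone is the only enolisable partner, the aryl aldehyde cannot self-condense, and the conjugated (E,E)-dienone should precipitate.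

Step 2
Reactants: 3 (1E,4E)-1,5-bis[4-(benzyloxy)phenyl]penta-1,4-dien-3-one
Product: 4 1,5-bis[4-(benzyloxy)phenyl]pentan-3-one
Conditions: H2 (1 atm), 10% Pd/C, Ph2S (cat.), EtOAc, rt
Reagents that add atoms: none
Why: Catalytic hydrogenation over sulfide-poisoned Pd/C should saturate both enone C=C bonds, while the poisoned catalyst is expected to leave the aryl benzyl ethers and the dialkyl ketone untouched.

Step 3
Reactants: 5 3-(benzyloxy)benzyl bromide; 6 propyne
Product: 9 methyl 5-[3-(benzyloxy)phenyl]pent-2-ynoate, via 1,3-dilithiopropyne 7 (not isolated), via lithium 4-[3-(benzyloxy)phenyl]but-1-yn-1-ide 8 (not isolated)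
Conditions: 6, n-BuLi (2 equiv per 6), TMEDA, THF–hexane, −78 → 0 °C; then 5, −78 → −20 °C; then ClCO2Me, −78 °C → rt
Reagents that add atoms: methyl chloroformate, COC(=O)Cl
Why: Sequential alkylation–acylation of a propargylic dianion, in which the more basic sp3 terminus of 7 displaces the benzylic bromide (SN2) and the remaining acetylide 8 is C-acylated by the chloroformate.

Step 4
Reactants: 9 methyl 5-[3-(benzyloxy)phenyl]pent-2-ynoate
Product: 10 methyl 5-[5-(benzyloxy)-2-bromophenyl]pent-2-ynoate
Conditions: NBS (1.05 equiv), MeCN, 0 °C → rt, dark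
Reagents that add atoms: N-bromosuccinimide, O=C1CCC(=O)N1Br
Why: Electrophilic aromatic bromination with NBS in a polar solvent should go para to the alkoxy group (ortho to the side chain), and the electron-poor ynoate and the unactivated benzyl ring should not react.

Step 5
Reactants: 4 1,5-bis[4-(benzyloxy)phenyl]pentan-3-one; 10 methyl 5-[5-(benzyloxy)-2-bromophenyl]pent-2-ynoate
Product: 13 2,4-bis[4-(benzyloxy)benzyl]-5-{2-[5-(benzyloxy)-2-bromophenyl]ethyl}benzene-1,3-diol, via sodium enolate 11 (not isolated), via Michael-adduct dienolate 12 (not isolated)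
Conditions: NaHMDS (1.05 equiv), THF, −78 °C; then 10, −78 → 0 °C; then NaOMe (3 equiv), MeOH, 65 °C; aq. HCl
Reagents that add atoms: none
Why: Proposed new method: the sodium enolate 11 of the symmetric ketone (only one enolate is possible) should add 1,4 to C3 of ynoate 10 (Michael addition, forming C4–C5) and proton transfer gives the stabilised dienolate 12, after which under NaOMe/MeOH at 65 °C the minor enolate at the other α-carbon acylates the ester (Dieckmann condensation, forming C2–C1 with loss of methoxide) and the cyclohexene-1,3-dione tautomerises to the resorcinol, whose phenoxide makes the sequence irreversible. The closest known reaction type is the Michael–Dieckmann synthesis of resorcinols from 2-alkynoates and doubly stabilised ketones (3-oxoglutarates, β-keto esters); new here is a non-stabilised dialkyl ketone as donor, for which the usual outcome with alkynoates is O-acylation to a 2-pyranone. The single ring closure is a 6-(enolendo)-exo-trig acylation. No stereocentre is formed, and the substitution pattern is fixed by connectivity, because the ketone carbon can only become the C–OH flanked by both benzyl-bearing carbons, the ynoate β-carbon carries the arylethyl chain and the ester carbon becomes the second C–OH. The step needs 1,4- over 1,2-addition and C- over O-acylation: the soft sodium enolate and the β-polarised triple bond favour conjugate addition, and methoxide in methanol should reopen any 2-pyranone to 12, so that all prototropic isomers (ynoate, allenoate, E/Z enoates) drain into the aromatic product.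

Step 6
Reactants: 13 2,4-bis[4-(benzyloxy)benzyl]-5-{2-[5-(benzyloxy)-2-bromophenyl]ethyl}benzene-1,3-diol
Product: 14 2,6-bis[4-(benzyloxy)benzyl]-3-{2-[5-(benzyloxy)-2-bromophenyl]ethyl}-5-methoxyphenol
Conditions: MeI (1.05 equiv), K2CO3, acetone, rt
Reagents that add atoms: iodomethane, CI
Why: Williamson etherification, in which the phenoxide with one ortho substituent should be methylated first and the hydroxyl flanked by two benzyl groups more slowly, favouring the monoether, and because step 7 fills the last ring position, methylation at either oxygen would lead to the same constitution.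

Step 7
Reactants: 14 2,6-bis[4-(benzyloxy)benzyl]-3-{2-[5-(benzyloxy)-2-bromophenyl]ethyl}-5-methoxyphenol; 15 [4-(benzyloxy)phenyl]methanol
Product: 16 2,4,6-tris[4-(benzyloxy)benzyl]-3-{2-[5-(benzyloxy)-2-bromophenyl]ethyl}-5-methoxyphenol
Conditions: 15 (1.2 equiv, slow addition), Sc(OTf)3 (5 mol %), MeNO2, rt
Reagents that add atoms: none
Why: Friedel–Crafts benzylation with a benzylic alcohol under Lewis acid catalysis, in which the stabilised 4-alkoxybenzyl cation should attack the only free position of ring A, para to the free hydroxyl and far more nucleophilic than the brominated ring B or the alkoxyphenyl rings.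

Step 8
Reactants: 16 2,4,6-tris[4-(benzyloxy)benzyl]-3-{2-[5-(benzyloxy)-2-bromophenyl]ethyl}-5-methoxyphenol; 17 4-(benzyloxy)benzyl chloride
Product: 19 2,4,6-tris[4-(benzyloxy)benzyl]-3-(2-{5-(benzyloxy)-2-[4-(benzyloxy)benzyl]phenyl}ethyl)-5-methoxyphenol, via benzylic zinc chloride 18 (not isolated)
Conditions: 17, Zn dust, LiCl, THF, rt; then 16, Pd(OAc)2 (2 mol %), SPhos (4 mol %), THF, rt → 50 °C (18 in excess, slow addition)
Reagents that add atoms: none
Why: Negishi cross-coupling, in which LiCl-mediated zinc insertion into the benzylic chloride gives 18, which should couple with the aryl bromide under Pd/biarylphosphine catalysis that tolerates ortho substitution and, with excess reagent, a free hindered phenol.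

Step 9
Reactants: 19 2,4,6-tris[4-(benzyloxy)benzyl]-3-(2-{5-(benzyloxy)-2-[4-(benzyloxy)benzyl]phenyl}ethyl)-5-methoxyphenol
Product: 20 Bleochrin B
Conditions: H2 (1 atm), 10% Pd/C, EtOAc–MeOH, rt
Reagents that add atoms: none
Why: Hydrogenolysis of the five aryl benzyl ethers should free the phenols, while the aryl methyl ether and the diarylmethane and bibenzyl C–C bonds are inert under these conditions.

**Compound list**

1 | 4-(benzyloxy)benzaldehyde | O=Cc1ccc(OCc2ccccc2)cc1 | starting material
2 | acetone | CC(C)=O | starting material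
3 | (1E,4E)-1,5-bis[4-(benzyloxy)phenyl]penta-1,4-dien-3-one | O=C(/C=C/c1ccc(OCc2ccccc2)cc1)/C=C/c1ccc(OCc2ccccc2)cc1 | intermediate
4 | 1,5-bis[4-(benzyloxy)phenyl]pentan-3-one | O=C(CCc1ccc(OCc2ccccc2)cc1)CCc1ccc(OCc2ccccc2)cc1 | intermediate
5 | 3-(benzyloxy)benzyl bromide | BrCc1cccc(OCc2ccccc2)c1 | starting material
6 | propyne | CC#C | starting material
7 | 1,3-dilithiopropyne | [Li]CC#C[Li] | intermediate (not isolated)
8 | lithium 4-[3-(benzyloxy)phenyl]but-1-yn-1-ide | [Li]C#CCCc1cccc(OCc2ccccc2)c1 | intermediate (not isolated)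
9 | methyl 5-[3-(benzyloxy)phenyl]pent-2-ynoate | COC(=O)C#CCCc1cccc(OCc2ccccc2)c1 | intermediate
10 | methyl 5-[5-(benzyloxy)-2-bromophenyl]pent-2-ynoate | COC(=O)C#CCCc1cc(OCc2ccccc2)ccc1Br | intermediate
11 | sodium 1,5-bis[4-(benzyloxy)phenyl]pent-2-en-3-olate (enolate of 4, geometry not defined) | [Na+].[O-]C(=CCc1ccc(OCc2ccccc2)cc1)CCc1ccc(OCc2ccccc2)cc1 | intermediate (not isolated)
12 | sodium dienolate (C5 enolate, geometries not defined) of methyl 4-[4-(benzyloxy)benzyl]-3-{2-[5-(benzyloxy)-2-bromophenyl]ethyl}-7-[4-(benzyloxy)phenyl]-5-oxohept-2-enoate | [Na+].[O-]C(CCc1ccc(OCc2ccccc2)cc1)=C(Cc1ccc(OCc2ccccc2)cc1)C(CCc1cc(OCc2ccccc2)ccc1Br)=CC(=O)OC | intermediate (not isolated)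
13 | 2,4-bis[4-(benzyloxy)benzyl]-5-{2-[5-(benzyloxy)-2-bromophenyl]ethyl}benzene-1,3-diol | Oc1cc(CCc2cc(OCc3ccccc3)ccc2Br)c(Cc2ccc(OCc3ccccc3)cc2)c(O)c1Cc1ccc(OCc2ccccc2)cc1 | intermediate
14 | 2,6-bis[4-(benzyloxy)benzyl]-3-{2-[5-(benzyloxy)-2-bromophenyl]ethyl}-5-methoxyphenol | COc1cc(CCc2cc(OCc3ccccc3)ccc2Br)c(Cc2ccc(OCc3ccccc3)cc2)c(O)c1Cc1ccc(OCc2ccccc2)cc1 | intermediate
15 | [4-(benzyloxy)phenyl]methanol | OCc1ccc(OCc2ccccc2)cc1 | starting material
16 | 2,4,6-tris[4-(benzyloxy)benzyl]-3-{2-[5-(benzyloxy)-2-bromophenyl]ethyl}-5-methoxyphenol | COc1c(Cc2ccc(OCc3ccccc3)cc2)c(O)c(Cc2ccc(OCc3ccccc3)cc2)c(CCc2cc(OCc3ccccc3)ccc2Br)c1Cc1ccc(OCc2ccccc2)cc1 | intermediate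
17 | 4-(benzyloxy)benzyl chloride | ClCc1ccc(OCc2ccccc2)cc1 | starting material
18 | [4-(benzyloxy)benzyl]zinc chloride | Cl[Zn]Cc1ccc(OCc2ccccc2)cc1 | intermediate (not isolated)
19 | 2,4,6-tris[4-(benzyloxy)benzyl]-3-(2-{5-(benzyloxy)-2-[4-(benzyloxy)benzyl]phenyl}ethyl)-5-methoxyphenol | COc1c(Cc2ccc(OCc3ccccc3)cc2)c(O)c(Cc2ccc(OCc3ccccc3)cc2)c(CCc2cc(OCc3ccccc3)ccc2Cc2ccc(OCc3ccccc3)cc2)c1Cc1ccc(OCc2ccccc2)cc1 | intermediate
20 | Bleochrin B, 2,4,6-tris(4-hydroxybenzyl)-3-{2-[5-hydroxy-2-(4-hydroxybenzyl)phenyl]ethyl}-5-methoxyphenol | COc1c(Cc2ccc(O)cc2)c(O)c(Cc2ccc(O)cc2)c(CCc2cc(O)ccc2Cc2ccc(O)cc2)c1Cc1ccc(O)cc1 | target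

**Total step count:** 9. **Longest linear sequence:** 7 steps (1, 2, 5, 6, 7, 8, 9 from aldehyde 1; equally 3, 4, 5, 6, 7, 8, 9 from bromide 5).

**Steps most likely to fail**

Step 5 (Proposed new method). The conjugate adduct may close through oxygen and stop at a 2-pyranone, the enolate may add 1,2 to the ester, or the non-stabilised enolate may self-condense before it finds the ynoate. The fallback uses the established doubly stabilised donor and sets out from 10. Commercial dimethyl 3-oxopentanedioate and 10 (NaH, THF, 0 °C → reflux) should undergo the known Michael–Dieckmann condensation to dimethyl 4-{2-[5-(benzyloxy)-2-bromophenyl]ethyl}-2,6-dihydroxybenzene-1,3-dicarboxylate F1. Saponification (KOH, aq. MeOH, reflux) gives 4-{2-[5-(benzyloxy)-2-bromophenyl]ethyl}-2,6-dihydroxybenzene-1,3-dicarboxylic acid F2, which on acidification and warming should lose both carboxyl groups to give 5-{2-[5-(benzyloxy)-2-bromophenyl]ethyl}benzene-1,3-diol F3. Mono-O-methylation of the two equivalent hydroxyls (MeI 1 equiv, K2CO3, acetone, recovered diol recycled) gives 3-{2-[5-(benzyloxy)-2-bromophenyl]ethyl}-5-methoxyphenol F4. Exhaustive threefold Friedel–Crafts benzylation of ring A with 15 (3.3 equiv, Sc(OTf)3, MeNO2) fills C2, C4 and C6 and comes back to the route at 16; ketone 4 is not needed in this variant.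

Step 7. Acid may induce transbenzylation (retro-Friedel–Crafts loss or migration of the alkoxybenzyl groups already on ring A), the benzylic alcohol may self-condense, or attack at the flanked C6 may be slow. The fallback sets out from 14 and replaces the electrophilic benzylation by halogenation and cross-coupling. NBS (1.0 equiv, MeCN, 0 °C) should brominate C6, para to the free hydroxyl, to give 2,6-bis[4-(benzyloxy)benzyl]-4-bromo-3-{2-[5-(benzyloxy)-2-bromophenyl]ethyl}-5-methoxyphenol F5. A twofold Negishi coupling with 18 (made from 17 as in step 8, in excess, Pd(OAc)2/SPhos, THF, 50 °C) then installs both remaining benzyl groups and comes back to the route at 19, by-passing 16.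

Step 8. The free phenol may protonate the benzylic zinc reagent, and oxidative addition into the electron-rich, ortho-substituted C–Br bond may be slow, so that hydrodebromination and homocoupling of the zinc reagent take over. The fallback sets out from 16 and forms the diarylmethane by carbonyl addition and deoxygenation. Deprotonation of the phenol (NaH, THF) and Br/Li exchange (n-BuLi, −78 °C) give sodium 2,4,6-tris[4-(benzyloxy)benzyl]-3-{2-[5-(benzyloxy)-2-lithiophenyl]ethyl}-5-methoxyphenolate F6. Addition to aldehyde 1 gives 2,4,6-tris[4-(benzyloxy)benzyl]-3-[2-(5-(benzyloxy)-2-{[4-(benzyloxy)phenyl](hydroxy)methyl}phenyl)ethyl]-5-methoxyphenol F7 (racemic carbinol). Ionic hydrogenation (Et3SiH, TFA, CH2Cl2, 0 °C) removes the doubly benzylic hydroxyl and comes back to the route at 19.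

**Further compounds**

F1 | step 5 | dimethyl 4-{2-[5-(benzyloxy)-2-bromophenyl]ethyl}-2,6-dihydroxybenzene-1,3-dicarboxylate | COC(=O)c1c(O)cc(CCc2cc(OCc3ccccc3)ccc2Br)c(C(=O)OC)c1O
F2 | step 5 | 4-{2-[5-(benzyloxy)-2-bromophenyl]ethyl}-2,6-dihydroxybenzene-1,3-dicarboxylic acid | OC(=O)c1c(O)cc(CCc2cc(OCc3ccccc3)ccc2Br)c(C(O)=O)c1O
F3 | step 5 | 5-{2-[5-(benzyloxy)-2-bromophenyl]ethyl}benzene-1,3-diol | Oc1cc(O)cc(CCc2cc(OCc3ccccc3)ccc2Br)c1
F4 | step 5 | 3-{2-[5-(benzyloxy)-2-bromophenyl]ethyl}-5-methoxyphenol | COc1cc(O)cc(CCc2cc(OCc3ccccc3)ccc2Br)c1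
F5 | step 7 | 2,6-bis[4-(benzyloxy)benzyl]-4-bromo-3-{2-[5-(benzyloxy)-2-bromophenyl]ethyl}-5-methoxyphenol | COc1c(Br)c(CCc2cc(OCc3ccccc3)ccc2Br)c(Cc2ccc(OCc3ccccc3)cc2)c(O)c1Cc1ccc(OCc2ccccc2)cc1
F6 | step 8 | sodium 2,4,6-tris[4-(benzyloxy)benzyl]-3-{2-[5-(benzyloxy)-2-lithiophenyl]ethyl}-5-methoxyphenolate | [Na+].COc1c(Cc2ccc(OCc3ccccc3)cc2)c([O-])c(Cc2ccc(OCc3ccccc3)cc2)c(CCc2cc(OCc3ccccc3)ccc2[Li])c1Cc1ccc(OCc2ccccc2)cc1
F7 | step 8 | 2,4,6-tris[4-(benzyloxy)benzyl]-3-[2-(5-(benzyloxy)-2-{[4-(benzyloxy)phenyl](hydroxy)methyl}phenyl)ethyl]-5-methoxyphenol (racemic) | COc1c(Cc2ccc(OCc3ccccc3)cc2)c(O)c(Cc2ccc(OCc3ccccc3)cc2)c(CCc2cc(OCc3ccccc3)ccc2C(O)c2ccc(OCc3ccccc3)cc2)c1Cc1ccc(OCc2ccccc2)cc1
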